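## Retrosynthetic overview

1. **Feature.** Ring A is the methoxy ring, with C1 defined as the carbon bearing the CH2CH2 bridge. It carries five contiguous substituents: C1 bridge, C2 4-hydroxybenzyl, C3 OMe, C4 4-hydroxybenzyl, C5 OH; only C6 is H. Benzylation of a purchased resorcinol ring cannot distinguish C2, C4 and C6, nor O3 from O5.
2. **Key disconnection.** Ring A is built last by a thermal cyclobutenone/ynol ether benzannulation that makes C2–C3 and C4–C5 ([2+2]) and then C5–C6 (6π closure). The cyclobutenone supplies C1, C2, C5 and C6 together with ring B and two benzyl groups. MeO–C≡C–CH2Ar supplies C3 and C4 with the OMe and the third benzyl group.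
3. **Cyclobutenone.** It comes from the same ynol ether by [2+2] with ketene, then Grignard addition of the ring-B side chain with enone transposition. All six carbons of ring A therefore stem from two copies of one ynol ether and one ketene.
4. **Ring-B fragment.** An oxa-Pictet–Spengler tether places the benzylic carbon at C6' (para to 3'-OH, ortho to the bridge). Hydrogenolysis then opens the temporary isochroman.
5. **Ring order.** Isochroman (temporary), then the four-membered ring, then ring A. One global debenzylation ends the route.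

Key step: step 7

Remark: the target has no stereocentre, stereogenic axis or stereogenic double bond. It is achiral, so no enantiomer has to be selected. The stereocentres of a few passing intermediates are racemic and are erased later.

## Route

Step 1
Reactants: 1 2-(3-hydroxyphenyl)ethanol; 2 4-hydroxybenzaldehyde
Product: 4 3-(2-hydroxyethyl)-4-(4-hydroxybenzyl)phenol, via isochromanol 3 (not isolated)
Conditions: p-TsOH·H2O (10 mol %), MeOH, rt; then 10% Pd/C, H2 (1 atm), same flask, rt
Reagents that add atoms: none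
Why: Oxa-Pictet–Spengler cyclisation, in which the oxocarbenium ion tethered through the side-chain oxygen can reach only C2' and C6' and should attack C6' para to the phenol OH, followed by hydrogenolysis of the doubly benzylic C–O bond of racemic 3, which erases its stereocentre and frees the primary alcohol.

Step 2
Reactants: 4 3-(2-hydroxyethyl)-4-(4-hydroxybenzyl)phenol
Product: 5 2-{5-(benzyloxy)-2-[4-(benzyloxy)benzyl]phenyl}ethan-1-ol
Conditions: BnBr (2.2 equiv), K2CO3, acetone, reflux
Reagents that add atoms: benzyl bromide, BrCc1ccccc1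
Why: Williamson ether synthesis, in which carbonate deprotonates only the two phenols, so the primary alcohol should stay free.

Step 3
Reactants: 5 2-{5-(benzyloxy)-2-[4-(benzyloxy)benzyl]phenyl}ethan-1-ol
Product: 6 4-(benzyloxy)-1-[4-(benzyloxy)benzyl]-2-(2-bromoethyl)benzene
Conditions: CBr4, PPh3, CH2Cl2, 0 °C
Reagents that add atoms: carbon tetrabromide, BrC(Br)(Br)Br
Why: Appel reaction of an unhindered primary alcohol under neutral conditions that leave aryl benzyl ethers untouched.

Step 4
Reactants: 7 2-chloro-1,1-dimethoxyethane; 8 1-(benzyloxy)-4-(bromomethyl)benzene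
Product: 10 1-(benzyloxy)-4-(3-methoxyprop-2-yn-1-yl)benzene, via lithium methoxyacetylide 9 (not isolated)
Conditions: 7 (1.2 equiv), LDA (3.6 equiv), THF, 0 °C; then 8, DMPU, −78 °C → rt; water quench
Reagents that add atoms: none
Why: Double β-elimination (MeOH, then HCl) and deprotonation of the chloroacetal gives the alkoxyacetylide, whose SN2 alkylation with a reactive bromide is the known route to 1-alkoxyalk-1-ynes, and the hindered amine released from LDA should not compete for 8.

Step 5
Reactants: 10 1-(benzyloxy)-4-(3-methoxyprop-2-yn-1-yl)benzene; 11 acetyl chloride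
Product: 13 2-[4-(benzyloxy)benzyl]-3-methoxycyclobut-2-en-1-one, via ketene 12 (not isolated)
Conditions: Et3N (2 equiv), 11 (1.5 equiv, syringe pump), CH2Cl2, 0 °C → rt
Reagents that add atoms: none
Why: Ketene–alkoxyalkyne [2+2] cycloaddition, in which the nucleophilic alkyne carbon bearing the benzyl group bonds to the ketene carbonyl carbon, so only the 2-benzyl-3-methoxy regioisomer should form.

Step 6
Reactants: 6 4-(benzyloxy)-1-[4-(benzyloxy)benzyl]-2-(2-bromoethyl)benzene; 13 2-[4-(benzyloxy)benzyl]-3-methoxycyclobut-2-en-1-one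
Product: 16 2-[4-(benzyloxy)benzyl]-3-(2-{5-(benzyloxy)-2-[4-(benzyloxy)benzyl]phenyl}ethyl)cyclobut-2-en-1-one, via Grignard reagent 14 (not isolated), via cyclobutenol 15 (not isolated)
Conditions: 6, Mg, THF, rt → 40 °C; then 13, THF, −78 → 0 °C; then 1 M HCl, THF, 0 °C → rt
Reagents that add atoms: water, O
Why: 1,2-Addition of a Grignard reagent to a vinylogous ester followed by acid hydrolysis with allylic transposition (Stork–Danheiser-type enone transposition), favoured because enolisation of 13 would give a cyclobutadiene-like enolate, with the stereocentre of racemic 15 lost on forming the enone.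

Step 7
Reactants: 16 2-[4-(benzyloxy)benzyl]-3-(2-{5-(benzyloxy)-2-[4-(benzyloxy)benzyl]phenyl}ethyl)cyclobut-2-en-1-one; 10 1-(benzyloxy)-4-(3-methoxyprop-2-yn-1-yl)benzene
Product: 21 2,4-bis[4-(benzyloxy)benzyl]-5-(2-{5-(benzyloxy)-2-[4-(benzyloxy)benzyl]phenyl}ethyl)-3-methoxyphenol (tetra-O-benzyl bleochrin A), via vinylketene 17 (not isolated), via vinylcyclobutenone 18 (not isolated), via dienylketene 19 (not isolated), via cyclohexadienone 20 (not isolated)
Conditions: 10 (1.3 equiv), toluene (0.5 M), sealed tube, 110 °C, then 150 °C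
Reagents that add atoms: none
Why: Danheiser benzannulation, a cascade of four pericyclic steps and a tautomerisation: 4π electrocyclic opening of 16 (C(=O)–CH2 bond) gives vinylketene 17, [2+2] cycloaddition of its ketene C=C with ynol ether 10 gives 4-vinylcyclobutenone 18, 4π opening of 18 gives dienylketene 19, and 6π electrocyclisation gives dienone 20, which enolises to phenol 21. The closest known reaction type is exactly this thermal annulation of 2,3-dialkylcyclobutenones with internal 1-methoxyalkynes, which is known to deliver penta- and hexasubstituted resorcinol monomethyl ethers. Ring A is the only ring closed: C4–C5 and C2–C3 are made in the [2+2] step, and the ring is closed at C5–C6 by a thermally allowed disrotatory 6π electrocyclisation onto the unsubstituted =CH2 terminus. No stereocentre remains in 21, because the quaternary carbon of racemic 18 is erased in the second ring opening. The selectivity needed is the orientation of the [2+2] step, and polarity secures it: the nucleophilic alkyne carbon β to OMe (the one bearing the benzyl group) bonds to the electrophilic ketene carbonyl carbon, so OMe must land at C3 between the two benzyl groups and meta to the new C5–OH, C6 stays H, and the two oxygens are differentiated from the outset. Opening of 18 with the vinyl group turned outward is reversible and so drains through the productive isomer 19, and a methyl ynol ether, unlike an ethyl one, cannot lose an alkene by retro-ene fragmentation at this temperature.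

Step 8
Reactants: 21 tetra-O-benzyl bleochrin A
Product: 22 bleochrin A
Conditions: H2 (1 atm), 10% Pd/C, EtOAc/MeOH, rt
Reagents that add atoms: none
Why: Catalytic hydrogenolysis of the four aryl benzyl ethers, to which the diarylmethane and bibenzyl C–C bonds and the aryl methyl ether are inert.

## Compound list

1 | 2-(3-hydroxyphenyl)ethanol | OCCc1cccc(O)c1 | starting material
2 | 4-hydroxybenzaldehyde | O=Cc1ccc(O)cc1 | starting material
3 | 1-(4-hydroxyphenyl)-3,4-dihydro-1H-isochromen-6-ol (racemic) | Oc1ccc(cc1)C1OCCc2cc(O)ccc12 | intermediate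
4 | 3-(2-hydroxyethyl)-4-(4-hydroxybenzyl)phenol | OCCc1cc(O)ccc1Cc1ccc(O)cc1 | intermediate
5 | 2-{5-(benzyloxy)-2-[4-(benzyloxy)benzyl]phenyl}ethan-1-ol | OCCc1cc(OCc2ccccc2)ccc1Cc1ccc(OCc2ccccc2)cc1 | intermediate
6 | 4-(benzyloxy)-1-[4-(benzyloxy)benzyl]-2-(2-bromoethyl)benzene | BrCCc1cc(OCc2ccccc2)ccc1Cc1ccc(OCc2ccccc2)cc1 | intermediate
7 | 2-chloro-1,1-dimethoxyethane | COC(CCl)OC | starting material
8 | 1-(benzyloxy)-4-(bromomethyl)benzene | BrCc1ccc(OCc2ccccc2)cc1 | starting material
9 | lithium methoxyacetylide | [Li]C#COC | intermediate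
10 | 1-(benzyloxy)-4-(3-methoxyprop-2-yn-1-yl)benzene | COC#CCc1ccc(OCc2ccccc2)cc1 | intermediate
11 | acetyl chloride | CC(=O)Cl | starting material
12 | ketene | C=C=O | intermediate
13 | 2-[4-(benzyloxy)benzyl]-3-methoxycyclobut-2-en-1-one | COC1=C(Cc2ccc(OCc3ccccc3)cc2)C(=O)C1 | intermediate
14 | (2-{5-(benzyloxy)-2-[4-(benzyloxy)benzyl]phenyl}ethyl)magnesium bromide | Br[Mg]CCc1cc(OCc2ccccc2)ccc1Cc1ccc(OCc2ccccc2)cc1 | intermediate
15 | 2-[4-(benzyloxy)benzyl]-1-(2-{5-(benzyloxy)-2-[4-(benzyloxy)benzyl]phenyl}ethyl)-3-methoxycyclobut-2-en-1-ol (racemic) | COC1=C(Cc2ccc(OCc3ccccc3)cc2)C(O)(CCc2cc(OCc3ccccc3)ccc2Cc2ccc(OCc3ccccc3)cc2)C1 | intermediate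
16 | 2-[4-(benzyloxy)benzyl]-3-(2-{5-(benzyloxy)-2-[4-(benzyloxy)benzyl]phenyl}ethyl)cyclobut-2-en-1-one | O=C1CC(CCc2cc(OCc3ccccc3)ccc2Cc2ccc(OCc3ccccc3)cc2)=C1Cc1ccc(OCc2ccccc2)cc1 | intermediate
17 | vinylketene: 2-[4-(benzyloxy)benzyl]-3-(2-arylethyl)buta-1,3-dien-1-one (aryl = 5-(benzyloxy)-2-[4-(benzyloxy)benzyl]phenyl) | O=C=C(Cc1ccc(OCc2ccccc2)cc1)C(=C)CCc1cc(OCc2ccccc2)ccc1Cc1ccc(OCc2ccccc2)cc1 | intermediate
18 | 2,4-bis[4-(benzyloxy)benzyl]-3-methoxy-4-[4-arylbut-1-en-2-yl]cyclobut-2-en-1-one (racemic; aryl as in 17) | O=C1C(Cc2ccc(OCc3ccccc3)cc2)=C(OC)C1(Cc2ccc(OCc3ccccc3)cc2)C(=C)CCc2cc(OCc3ccccc3)ccc2Cc2ccc(OCc3ccccc3)cc2 | intermediate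
19 | dienylketene: (3E)-2,4-bis[4-(benzyloxy)benzyl]-3-methoxy-5-(2-arylethyl)hexa-1,3,5-trien-1-one (ketene and vinyl groups cis on the central C=C; aryl as in 17) | O=C=C(Cc1ccc(OCc2ccccc2)cc1)/C(OC)=C(Cc1ccc(OCc2ccccc2)cc1)\C(=C)CCc1cc(OCc2ccccc2)ccc1Cc1ccc(OCc2ccccc2)cc1 | intermediate
20 | 2,4-bis[4-(benzyloxy)benzyl]-3-methoxy-5-(2-arylethyl)cyclohexa-2,4-dien-1-one (aryl as in 17) | O=C1CC(CCc2cc(OCc3ccccc3)ccc2Cc2ccc(OCc3ccccc3)cc2)=C(Cc2ccc(OCc3ccccc3)cc2)C(OC)=C1Cc1ccc(OCc2ccccc2)cc1 | intermediate
21 | 2,4-bis[4-(benzyloxy)benzyl]-5-(2-{5-(benzyloxy)-2-[4-(benzyloxy)benzyl]phenyl}ethyl)-3-methoxyphenol (tetra-O-benzyl bleochrin A) | COc1c(Cc2ccc(OCc3ccccc3)cc2)c(O)cc(CCc2cc(OCc3ccccc3)ccc2Cc2ccc(OCc3ccccc3)cc2)c1Cc1ccc(OCc2ccccc2)cc1 | intermediate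
22 | bleochrin A (achiral) | COc1c(Cc2ccc(O)cc2)c(O)cc(CCc2cc(O)ccc2Cc2ccc(O)cc2)c1Cc1ccc(O)cc1 | target

## Step count and risks

- Total step count: 8
- Longest linear sequence: 6 (steps 1, 2, 3, 6, 7, 8)

### Steps most likely to fail

**1. Step 7.**
- What may go wrong:
  - The disubstituted vinylketene may react only slowly with an internal alkyne.
  - The vinylketene may then be lost by dimerisation or by acylating the phenol as it forms.
  - The cascade may stall at the four-membered adduct.
- Fallback: it sets out from 6 and 8 and comes back at 22. Ring A is closed by an anionic [3+3] Michael–Claisen condensation instead of a pericyclic cascade.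
  - Bromide 6 is alkylated with lithium acetylide–ethylenediamine (DMSO, rt) to 4-(benzyloxy)-1-[4-(benzyloxy)benzyl]-2-(but-3-yn-1-yl)benzene F1.
  - Carboxylation (n-BuLi, ClCO2Me, THF, −78 °C) gives methyl 5-{5-(benzyloxy)-2-[4-(benzyloxy)benzyl]phenyl}pent-2-ynoate F2.
  - Separately, two equivalents of 8 alkylate dimethyl 3-oxopentanedioate (K2CO3, acetone) to dimethyl 2,4-bis[4-(benzyloxy)benzyl]-3-oxopentanedioate F3.
  - Saponification and double decarboxylation (NaOH, aq. MeOH; acidify, warm) give the symmetric ketone 1,5-bis[4-(benzyloxy)phenyl]pentan-3-one F4. This ketone holds C2–C3–C4 with both benzyl groups.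
  - With t-BuOK in THF, the enolate of F4 should add to the β-carbon of F2 (C1–C2). The second α-carbon should then attack the ester (C4–C5). The enedione should tautomerise to 2,4-bis[4-(benzyloxy)benzyl]-5-(2-{5-(benzyloxy)-2-[4-(benzyloxy)benzyl]phenyl}ethyl)benzene-1,3-diol F5.
  - The less hindered C5–OH is benzylated (BnBr, 1 equiv, K2CO3) to 3-(benzyloxy)-2,6-bis[4-(benzyloxy)benzyl]-5-(2-{5-(benzyloxy)-2-[4-(benzyloxy)benzyl]phenyl}ethyl)phenol F6.
  - The remaining flanked OH is methylated (MeI, K2CO3, DMF) to penta-O-benzyl bleochrin A F7.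
  - Hydrogenolysis as in step 8 gives 22.

**2. Step 5.**
- What may go wrong:
  - The parent ketene made in the flask may self-condense.
  - The ynol ether may be acylated directly by acetyl chloride or its ammonium adduct.
  - The ynol ether may be hydrated by adventitious acid.
- Fallback: it sets out from 10 and comes back at 13. The cycloaddition is run with an activated, amine-free ketene surrogate, and the activating atoms are removed afterwards.
  - Dichloroketene (Cl3CCOCl, Zn–Cu, Et2O/DME) should add to 10 with the same orientation. The product is 2-[4-(benzyloxy)benzyl]-4,4-dichloro-3-methoxycyclobut-2-en-1-one F8.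
  - Reductive dechlorination (Zn, AcOH/TMEDA, EtOH) gives 13.

**3. Step 4.**
- What may go wrong:
  - The threefold reaction of the chloroacetal with a hindered amide may be incomplete.
  - Amine or methoxide may consume the benzylic bromide.
  - Base may isomerise the doubly activated propargylic CH2 of the product to the allene.
- Fallback: it sets out from 9 and comes back at 10. Generation of the acetylide is separated from C–C bond formation, and that bond is made by cross-coupling under neutral conditions.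
  - Acetylide 9 is trapped with Bu3SnCl to give distillable tributyl(methoxyethynyl)stannane F9.
  - A Stille coupling of F9 with 8 (Pd2(dba)3, P(2-furyl)3, THF, 50 °C) gives 10 in the absence of strong base, amine and methoxide.

## Further compounds

F1 | step 7 | 4-(benzyloxy)-1-[4-(benzyloxy)benzyl]-2-(but-3-yn-1-yl)benzene | C#CCCc1cc(OCc2ccccc2)ccc1Cc1ccc(OCc2ccccc2)cc1
F2 | step 7 | methyl 5-{5-(benzyloxy)-2-[4-(benzyloxy)benzyl]phenyl}pent-2-ynoate | COC(=O)C#CCCc1cc(OCc2ccccc2)ccc1Cc1ccc(OCc2ccccc2)cc1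
F3 | step 7 | dimethyl 2,4-bis[4-(benzyloxy)benzyl]-3-oxopentanedioate (mixture of diastereomers) | COC(=O)C(Cc1ccc(OCc2ccccc2)cc1)C(=O)C(Cc1ccc(OCc2ccccc2)cc1)C(=O)OC
F4 | step 7 | 1,5-bis[4-(benzyloxy)phenyl]pentan-3-one | O=C(CCc1ccc(OCc2ccccc2)cc1)CCc1ccc(OCc2ccccc2)cc1
F5 | step 7 | 2,4-bis[4-(benzyloxy)benzyl]-5-(2-{5-(benzyloxy)-2-[4-(benzyloxy)benzyl]phenyl}ethyl)benzene-1,3-diol | Oc1cc(CCc2cc(OCc3ccccc3)ccc2Cc2ccc(OCc3ccccc3)cc2)c(Cc2ccc(OCc3ccccc3)cc2)c(O)c1Cc1ccc(OCc2ccccc2)cc1
F6 | step 7 | 3-(benzyloxy)-2,6-bis[4-(benzyloxy)benzyl]-5-(2-{5-(benzyloxy)-2-[4-(benzyloxy)benzyl]phenyl}ethyl)phenol | Oc1c(Cc2ccc(OCc3ccccc3)cc2)c(OCc2ccccc2)cc(CCc2cc(OCc3ccccc3)ccc2Cc2ccc(OCc3ccccc3)cc2)c1Cc1ccc(OCc2ccccc2)cc1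
F7 | step 7 | 1-(benzyloxy)-2,4-bis[4-(benzyloxy)benzyl]-5-(2-{5-(benzyloxy)-2-[4-(benzyloxy)benzyl]phenyl}ethyl)-3-methoxybenzene (penta-O-benzyl bleochrin A) | COc1c(Cc2ccc(OCc3ccccc3)cc2)c(OCc2ccccc2)cc(CCc2cc(OCc3ccccc3)ccc2Cc2ccc(OCc3ccccc3)cc2)c1Cc1ccc(OCc2ccccc2)cc1
F8 | step 5 | 2-[4-(benzyloxy)benzyl]-4,4-dichloro-3-methoxycyclobut-2-en-1-one | COC1=C(Cc2ccc(OCc3ccccc3)cc2)C(=O)C1(Cl)Cl
F9 | step 4 | tributyl(methoxyethynyl)stannane | CCCC[Sn](CCCC)(CCCC)C#COC
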